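It is a pitfall to hold the charge of substrate against the exit rates: what meets intermediate B at any moment is the substrate still present, not the amount weighed in.

    intermediate D → side product A (k1 = 4.3 /s)
    intermediate A ⇌ intermediate B (K2 = 0.94, k2 = 0.30 /s)
    substrate + intermediate B → side product B (k3 = 820 /M/s)
    intermediate C → intermediate D (k4 = 0.011 /s)
    intermediate A ⇌ intermediate C (K5 = 0.55, k5 = 0.13 /s)
    substrate ⇌ intermediate A (K6 = 1.8, k6 = 0.096 /s)
    intermediate C → target (k7 = 0.078 /s)

| flask | substrate | time |
|---|---|---|
| violet | 6.0 × 10⁻⁵ M | 25 s |
| blue | 8.0 × 10⁻⁵ M | 25 s |
| grey | 1.2 × 10⁻⁴ M | 25 s |
| amber | 2.0 × 10⁻⁴ M | 25 s |
| green | 3.0 × 10⁻⁴ M | 25 s |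

* share of target in all that became target or side product A or side product B for violet, blue, grey, amber, green, in this order
* how the row runs (rises, then falls / falls all the way / rises all the way / falls, then rises / hardly changes)

**Which exits compete?** Intermediate C leaves for good with a summed first-order constant of 0.0890 /s, and a fraction 87.6% of that goes to target, while the rest passes through intermediate D, whose 4.3 /s is far faster than the step to target. Against this stands the step between substrate and intermediate B, in which each event removes two units of substrate as counted here.

**But intermediates B and C are transients, so how can you compare them?** Intermediate C lives about 3.07 s, which is shorter than the 7.2 s half-life of substrate in violet by the forward rate of its step alone, so I take it as quasi-steady behind intermediate A. With intermediate B near its balance with intermediate A, this gives [intermediate B]/[intermediate C] of about 2.35.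

**Where, then, does control change hands?** It changes at a concentration I reckon as 2.31 × 10⁻⁵ M, the crossing concentration: the [substrate] at which substrate lost to side product B equals substrate leaving through intermediate C. With that ratio of intermediates held, the second-order exit leads above it and the first-order exit leads below it. The violet charge, lowest of the row, is 2.60 times the crossing, and the green charge is 13.0 times.

**Your intermediate B is being eaten, so isn't that ratio too high?** Yes, at high loading. The pseudo-first-order drain at the crossing is 0.0189 /s, less than the return to intermediate A at 0.319 /s. With the green charge, though, that drain is 0.246 /s at the start, of like size, so I divide by a correction.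

**And which [substrate] do you use for a whole run?** This is my weakest step. By judgement, I take 0.333 of the charge, a third, as the substrate level seen by the exits. That gives a ratio of second-order to first-order exit of 0.825 for violet and 3.45 for green, so I expect target shares of 48.0% and 19.7%, with a fall between them.

The forecast gave 49%, 43%, 36%, 29% and 24%, a row that falls all the way, on the ground that “Second-order loss grows with loading, so the share falls throughout.” My green figure is lower than its 24%.

The flasks give 47.6%, 42.0%, 34.6%, 26.5% and 21.3%, a row that falls all the way. Violet's substrate at 25.0 s is 1.08 × 10⁻⁵ M, below the crossing of 2.31 × 10⁻⁵ M. Green's substrate at 25.0 s is 3.33 × 10⁻⁵ M, still above it, and green holds side product B at 40.9% against target at 11.5%.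

The rate constants stand for no real mixture, and the outcome is calculated.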